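**Plan**

- Retrosynthesis: the palmitate C–O bond at C1 and the three O-benzyl bonds are cut first. Ring A is then cut at O1–C5 and N3–C4 into 2-(oxazol-5-yl)acetamide 19 and bromomethyl ketone 16. Ketone 16 is cut between C1 of the chain and the alkyne to give aldehyde 9 (open-chain 2-deoxy-L-fucose) and a two-carbon acetylide.
- Enabling feature: ring A is a 2,4-disubstituted oxazole with the chiral hexyl chain on C4 and the CH2 link to ring B on C2. Its O1–C2–N3 unit is therefore a primary amide and its C4–C5 unit a bromomethyl ketone.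
- Forward: L-fucose → fucal → 2-deoxy sugar → tribenzyl aldehyde → silyl ynone → (R)-propargylic alcohol → bromoalkyne → bromoketone 16. Ring B is bought inside acid 17, and ring A is closed onto it in step 13. Desilylation, palmitoylation and hydrogenolysis follow.
- Stereochemistry: C3, C4 and C5 of the chain are C3, C4 and C5 of L-fucose and are never touched. C1 is set by catalyst-controlled Ru–TsDPEN transfer hydrogenation of ynone 12.

Key step: step 13

Remark: chain positions C1–C6 run from the carbinol carbon on ring A to the methyl group. Compounds 2 and 6 are anomeric mixtures, 11 is a mixture of C3 epimers and 21 a mixture at its hemiaminal carbon; these centres are left undefined in the SMILES. L-Fucose is written open-chain although it reacts as the pyranose.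

**Route**

Step 1
Reactants: 1 L-fucose
Product: 4 di-O-acetyl-L-fucal (3,4-di-O-acetyl-1,5-anhydro-2,6-dideoxy-L-lyxo-hex-1-enitol), via tetra-O-acetyl-L-fucopyranose 2 (not isolated), via tri-O-acetyl-α-L-fucopyranosyl bromide 3 (not isolated)
Conditions: Ac2O, HBr/AcOH (cat.), rt; then HBr/AcOH (33%), rt; then NaOAc, Zn, CuSO4·5H2O, AcOH/H2O, 0 °C to rt (one pot)
Reagents that add atoms: acetic anhydride, CC(=O)OC(C)=O
Why: One-pot Fischer–Zach glycal synthesis, in which peracetylation, exchange of the anomeric acetate for bromide by HBr and zinc-mediated reductive elimination of bromide and the C2 acetate should deliver the glycal while C3, C4 and C5 are not touched.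

Step 2
Reactants: 4 di-O-acetyl-L-fucal
Product: 6 2-deoxy-L-fucose (2,6-dideoxy-L-lyxo-hexopyranose; anomeric mixture), via L-fucal 5 (not isolated)
Conditions: NaOMe (cat.), MeOH, rt; evaporate; then 0.1 M H2SO4, H2O, 0 °C to rt; BaCO3 neutralisation
Reagents that add atoms: water, O
Why: Zemplén transesterification frees the diol and acid-catalysed hydration of the enol ether (proton to C2, water to C1) then gives the 2-deoxy hemiacetal; removing the acetates first avoids the Ferrier-type allylic rearrangement that acylated glycals undergo in aqueous acid.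

Step 3
Reactants: 6 2-deoxy-L-fucose
Product: 7 (2S,3R,4S)-1-(1,3-dithian-2-yl)pentane-2,3,4-triol (2-deoxy-L-fucose propane-1,3-diyl dithioacetal)
Conditions: HS(CH2)3SH, conc. HCl, 0 °C to rt
Reagents that add atoms: propane-1,3-dithiol, SCCCS
Why: Fischer dithioacetalisation traps the open-chain aldehyde form of the hemiacetal as the 1,3-dithiane, which releases O5 from the ring so that all three hydroxyls can be protected alike.

Step 4
Reactants: 7 (2S,3R,4S)-1-(1,3-dithian-2-yl)pentane-2,3,4-triol
Product: 8 2-[(2S,3R,4S)-2,3,4-tris(benzyloxy)pentyl]-1,3-dithiane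
Conditions: NaH, BnBr, Bu4NI (cat.), DMF, 0 °C to rt
Reagents that add atoms: benzyl bromide, BrCc1ccccc1
Why: Threefold Williamson etherification; the dithiane C2–H is far too weakly acidic for NaH, so only the three alkoxides react.

Step 5
Reactants: 8 2-[(2S,3R,4S)-2,3,4-tris(benzyloxy)pentyl]-1,3-dithiane
Product: 9 (3S,4R,5S)-3,4,5-tris(benzyloxy)hexanal
Conditions: MeI, CaCO3, MeCN/H2O (9:1), 45 °C
Reagents that add atoms: water, O
Why: Alkylative dithioacetal hydrolysis, in which S-methylation turns sulfur into a sulfonium leaving group and water releases the aldehyde, while the CaCO3 buffer keeps the β-benzyloxy aldehyde from E1cB elimination.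

Step 6
Reactants: 9 (3S,4R,5S)-3,4,5-tris(benzyloxy)hexanal; 10 lithium (trimethylsilyl)acetylide (commercial 0.5 M solution in THF)
Product: 11 (5S,6R,7S)-5,6,7-tris(benzyloxy)-1-(trimethylsilyl)oct-1-yn-3-ol (mixture of C3 epimers)
Conditions: THF, −78 °C; then aq. NH4Cl
Reagents that add atoms: none
Why: 1,2-Addition of an alkynyllithium to the aldehyde at low temperature, faster than enolisation or β-elimination; the new carbinol centre is left uncontrolled because it is oxidised in the next step.

Step 7
Reactants: 11 (5S,6R,7S)-5,6,7-tris(benzyloxy)-1-(trimethylsilyl)oct-1-yn-3-ol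
Product: 12 (5S,6R,7S)-5,6,7-tris(benzyloxy)-1-(trimethylsilyl)oct-1-yn-3-one
Conditions: Dess–Martin periodinane, NaHCO3, CH2Cl2, 0 °C to rt
Reagents that add atoms: none
Why: Dess–Martin oxidation of a secondary propargylic alcohol under bicarbonate buffer, neutral enough to spare the β-benzyloxy group and the C–Si bond.

Step 8
Reactants: 12 (5S,6R,7S)-5,6,7-tris(benzyloxy)-1-(trimethylsilyl)oct-1-yn-3-one
Product: 13 (3R,5S,6R,7S)-5,6,7-tris(benzyloxy)-1-(trimethylsilyl)oct-1-yn-3-ol
Conditions: Ru[(R,R)-TsNCH(Ph)CH(Ph)NH](p-cymene) (2 mol %), i-PrOH, rt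
Reagents that add atoms: none
Why: Noyori asymmetric transfer hydrogenation of an alkynyl ketone, in which the (R,R)-TsDPEN ruthenium amide passes hydride and proton through a six-membered transition state with the alkyne in the place an aryl group would take, so the catalyst and not the remote C5 centre should set the new C3 carbinol as R; the base-free 16-electron complex avoids β-elimination of the benzyloxy group.

Step 9
Reactants: 13 (3R,5S,6R,7S)-5,6,7-tris(benzyloxy)-1-(trimethylsilyl)oct-1-yn-3-ol
Product: 14 (3R,5S,6R,7S)-5,6,7-tris(benzyloxy)-3-(tert-butyldimethylsilyloxy)-1-(trimethylsilyl)oct-1-yne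
Conditions: TBSCl, imidazole, DMF, rt
Reagents that add atoms: tert-butyldimethylsilyl chloride, CC(C)(C)[Si](C)(C)Cl
Why: Standard silylation of a secondary alcohol; the bulky ether later shields the α-carbon of the ketone and is orthogonal to the benzyl ethers.

Step 10
Reactants: 14 (3R,5S,6R,7S)-5,6,7-tris(benzyloxy)-3-(tert-butyldimethylsilyloxy)-1-(trimethylsilyl)oct-1-yne
Product: 15 (3R,5S,6R,7S)-5,6,7-tris(benzyloxy)-1-bromo-3-(tert-butyldimethylsilyloxy)oct-1-yne
Conditions: NBS, AgNO3 (10 mol %), acetone, rt, dark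
Reagents that add atoms: N-bromosuccinimide, O=C1CCC(=O)N1Br
Why: Silver-catalysed bromodesilylation, in which AgNO3 converts the alkynylsilane into a silver acetylide that NBS brominates, so the C-silyl group is exchanged for bromine in one operation without touching the O-silyl ether.

Step 11
Reactants: 15 (3R,5S,6R,7S)-5,6,7-tris(benzyloxy)-1-bromo-3-(tert-butyldimethylsilyloxy)oct-1-yne
Product: 16 (3R,5S,6R,7S)-5,6,7-tris(benzyloxy)-1-bromo-3-(tert-butyldimethylsilyloxy)octan-2-one
Conditions: (XPhos)AuNTf2 (3 mol %), H2O (3 equiv), ClCH2CH2Cl, rt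
Reagents that add atoms: water, O
Why: Gold-catalysed hydration of a 1-bromoalkyne, in which water adds to the gold-activated triple bond at the carbon remote from bromine and protodeauration gives the bromomethyl ketone; the neutral conditions should leave the α-silyloxy stereocenter, the TBS ether and the benzyl ethers intact.

Step 12
Reactants: 17 2-(oxazol-5-yl)acetic acid
Product: 19 2-(oxazol-5-yl)acetamide, via acylimidazole 18 (not isolated)
Conditions: CDI, THF, rt; then aq. NH3 (28%), 0 °C to rt
Reagents that add atoms: ammonia, N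
Why: Amide formation through the acylimidazole, in which CDI activates the acid with loss of CO2 and ammonia displaces imidazole, conditions under which ring B and its CH2 group are inert.

Step 13
Reactants: 16 (3R,5S,6R,7S)-5,6,7-tris(benzyloxy)-1-bromo-3-(tert-butyldimethylsilyloxy)octan-2-one; 19 2-(oxazol-5-yl)acetamide
Product: 22 4-[(1R,3S,4R,5S)-3,4,5-tris(benzyloxy)-1-(tert-butyldimethylsilyloxy)hexyl]-2-(oxazol-5-ylmethyl)oxazole, via imidate 20 (not isolated), via hydroxyoxazoline 21 (not isolated)
Conditions: AgOTf (2.5 equiv), 2,6-di-tert-butyl-4-methylpyridine (1.5 equiv), EtOAc, 50 °C, dark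
Reagents that add atoms: none
Why: Silver-assisted Hantzsch (Blümlein–Lewy) oxazole synthesis: Ag+ pulls bromide from the primary C–Br bond of 16 while the carbonyl oxygen of amide 19 displaces it to give imidate 20 (O1–C5), whose nitrogen adds to the ketone to give hydroxyoxazoline 21 (N3–C4), and loss of water aromatises ring A. The closest known reaction type is the AgOTf-promoted union of primary amides with α-bromoketones to 2,4-disubstituted oxazoles. Ring A closes in a 5-exo-trig mode, the imidate nitrogen attacking the exocyclic C=O. No stereocenter is created, and the only one at risk, the α-silyloxy carbon that becomes C1 of the chain, is shielded from enolisation by the TBS group and by the absence of any base stronger than the hindered pyridine, which only holds the liberated TfOH as its salt. Regioselectivity (chain at C4, not C5) is fixed by the bromomethyl ketone, since oxygen can alkylate only at the CH2Br carbon and nitrogen can condense only at the carbonyl carbon; chemoselectivity for the amide oxygen over the weakly basic nitrogen of ring B rests on halophilic activation, which favours the more nucleophilic amide oxygen.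

Step 14
Reactants: 22 4-[(1R,3S,4R,5S)-3,4,5-tris(benzyloxy)-1-(tert-butyldimethylsilyloxy)hexyl]-2-(oxazol-5-ylmethyl)oxazole
Product: 23 (1R,3S,4R,5S)-3,4,5-tris(benzyloxy)-1-[2-(oxazol-5-ylmethyl)oxazol-4-yl]hexan-1-ol
Conditions: Bu4NF, AcOH, THF, 0 °C to rt
Reagents that add atoms: none
Why: Fluoride-induced cleavage of the Si–O bond; buffering with AcOH keeps the medium non-basic so that neither the CH2 between the rings nor the benzyl ethers are affected.

Step 15
Reactants: 23 (1R,3S,4R,5S)-3,4,5-tris(benzyloxy)-1-[2-(oxazol-5-ylmethyl)oxazol-4-yl]hexan-1-ol; 24 palmitoyl chloride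
Product: 25 (1R,3S,4R,5S)-3,4,5-tris(benzyloxy)-1-[2-(oxazol-5-ylmethyl)oxazol-4-yl]hexyl hexadecanoate
Conditions: Et3N, DMAP (cat.), CH2Cl2, 0 °C to rt
Reagents that add atoms: none
Why: DMAP-catalysed acylation of the secondary alcohol with the acid chloride via the acylpyridinium ion; the C1 hydroxyl is the only free one and its configuration is retained because the C–O bond is not broken.

Step 16
Reactants: 25 (1R,3S,4R,5S)-3,4,5-tris(benzyloxy)-1-[2-(oxazol-5-ylmethyl)oxazol-4-yl]hexyl hexadecanoate
Product: 26 (1R,3S,4R,5S)-3,4,5-trihydroxy-1-[2-(oxazol-5-ylmethyl)oxazol-4-yl]hexyl hexadecanoate (CNP0240423.1)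
Conditions: H2 (1 atm), Pd(OH)2/C, EtOAc, rt
Reagents that add atoms: none
Why: Catalytic hydrogenolysis of the three benzyl ethers under neutral conditions, which the oxazole rings and the ester should tolerate and which should not induce acyl migration from O1 to O3.

**Compound list**

1 | L-fucose | O=C[C@@H](O)[C@H](O)[C@H](O)[C@H](C)O | starting material
2 | 1,2,3,4-tetra-O-acetyl-L-fucopyranose (anomeric mixture) | CC(=O)OC1[C@@H](OC(C)=O)[C@H](OC(C)=O)[C@H](OC(C)=O)[C@H](C)O1 | intermediate (not isolated)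
3 | 2,3,4-tri-O-acetyl-α-L-fucopyranosyl bromide | Br[C@H]1[C@@H](OC(C)=O)[C@H](OC(C)=O)[C@H](OC(C)=O)[C@H](C)O1 | intermediate (not isolated)
4 | 3,4-di-O-acetyl-L-fucal | C1=C[C@H](OC(C)=O)[C@H](OC(C)=O)[C@H](C)O1 | intermediate
5 | L-fucal | C1=C[C@H](O)[C@H](O)[C@H](C)O1 | intermediate (not isolated)
6 | 2-deoxy-L-fucose (pyranose, anomeric mixture) | OC1C[C@H](O)[C@H](O)[C@H](C)O1 | intermediate
7 | (2S,3R,4S)-1-(1,3-dithian-2-yl)pentane-2,3,4-triol | S1CCCSC1C[C@H](O)[C@H](O)[C@H](C)O | intermediate
8 | 2-[(2S,3R,4S)-2,3,4-tris(benzyloxy)pentyl]-1,3-dithiane | S1CCCSC1C[C@H](OCc2ccccc2)[C@H](OCc2ccccc2)[C@H](C)OCc2ccccc2 | intermediate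
9 | (3S,4R,5S)-3,4,5-tris(benzyloxy)hexanal | O=CC[C@H](OCc1ccccc1)[C@H](OCc1ccccc1)[C@H](C)OCc1ccccc1 | intermediate
10 | lithium (trimethylsilyl)acetylide | [Li]C#C[Si](C)(C)C | starting material
11 | (5S,6R,7S)-5,6,7-tris(benzyloxy)-1-(trimethylsilyl)oct-1-yn-3-ol (C3 epimers) | C[Si](C)(C)C#CC(O)C[C@H](OCc1ccccc1)[C@H](OCc1ccccc1)[C@H](C)OCc1ccccc1 | intermediate
12 | (5S,6R,7S)-5,6,7-tris(benzyloxy)-1-(trimethylsilyl)oct-1-yn-3-one | C[Si](C)(C)C#CC(=O)C[C@H](OCc1ccccc1)[C@H](OCc1ccccc1)[C@H](C)OCc1ccccc1 | intermediate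
13 | (3R,5S,6R,7S)-5,6,7-tris(benzyloxy)-1-(trimethylsilyl)oct-1-yn-3-ol | C[Si](C)(C)C#C[C@H](O)C[C@H](OCc1ccccc1)[C@H](OCc1ccccc1)[C@H](C)OCc1ccccc1 | intermediate
14 | (3R,5S,6R,7S)-5,6,7-tris(benzyloxy)-3-(tert-butyldimethylsilyloxy)-1-(trimethylsilyl)oct-1-yne | C[Si](C)(C)C#C[C@H](O[Si](C)(C)C(C)(C)C)C[C@H](OCc1ccccc1)[C@H](OCc1ccccc1)[C@H](C)OCc1ccccc1 | intermediate
15 | (3R,5S,6R,7S)-5,6,7-tris(benzyloxy)-1-bromo-3-(tert-butyldimethylsilyloxy)oct-1-yne | BrC#C[C@H](O[Si](C)(C)C(C)(C)C)C[C@H](OCc1ccccc1)[C@H](OCc1ccccc1)[C@H](C)OCc1ccccc1 | intermediate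
16 | (3R,5S,6R,7S)-5,6,7-tris(benzyloxy)-1-bromo-3-(tert-butyldimethylsilyloxy)octan-2-one | BrCC(=O)[C@H](O[Si](C)(C)C(C)(C)C)C[C@H](OCc1ccccc1)[C@H](OCc1ccccc1)[C@H](C)OCc1ccccc1 | intermediate
17 | 2-(oxazol-5-yl)acetic acid | OC(=O)Cc1cnco1 | starting material
18 | 1-(imidazol-1-yl)-2-(oxazol-5-yl)ethan-1-one | O=C(Cc1cnco1)n1ccnc1 | intermediate (not isolated)
19 | 2-(oxazol-5-yl)acetamide | NC(=O)Cc1cnco1 | intermediate
20 | (3R,5S,6R,7S)-5,6,7-tris(benzyloxy)-3-(tert-butyldimethylsilyloxy)-2-oxooctyl 2-(oxazol-5-yl)ethanimidate | N=C(Cc1cnco1)OCC(=O)[C@H](O[Si](C)(C)C(C)(C)C)C[C@H](OCc1ccccc1)[C@H](OCc1ccccc1)[C@H](C)OCc1ccccc1 | intermediate (not isolated)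
21 | 4-[(1R,3S,4R,5S)-3,4,5-tris(benzyloxy)-1-(tert-butyldimethylsilyloxy)hexyl]-2-(oxazol-5-ylmethyl)-4,5-dihydrooxazol-4-ol | OC1(COC(Cc2cnco2)=N1)[C@H](O[Si](C)(C)C(C)(C)C)C[C@H](OCc3ccccc3)[C@H](OCc3ccccc3)[C@H](C)OCc3ccccc3 | intermediate (not isolated)
22 | 4-[(1R,3S,4R,5S)-3,4,5-tris(benzyloxy)-1-(tert-butyldimethylsilyloxy)hexyl]-2-(oxazol-5-ylmethyl)oxazole | CC(C)(C)[Si](C)(C)O[C@H](C[C@H](OCc1ccccc1)[C@H](OCc1ccccc1)[C@H](C)OCc1ccccc1)c1coc(Cc2cnco2)n1 | intermediate
23 | (1R,3S,4R,5S)-3,4,5-tris(benzyloxy)-1-[2-(oxazol-5-ylmethyl)oxazol-4-yl]hexan-1-ol | O[C@H](C[C@H](OCc1ccccc1)[C@H](OCc1ccccc1)[C@H](C)OCc1ccccc1)c1coc(Cc2cnco2)n1 | intermediate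
24 | palmitoyl chloride | CCCCCCCCCCCCCCCC(=O)Cl | starting material
25 | (1R,3S,4R,5S)-3,4,5-tris(benzyloxy)-1-[2-(oxazol-5-ylmethyl)oxazol-4-yl]hexyl hexadecanoate | CCCCCCCCCCCCCCCC(=O)O[C@H](C[C@H](OCc1ccccc1)[C@H](OCc1ccccc1)[C@H](C)OCc1ccccc1)c1coc(Cc2cnco2)n1 | intermediate
26 | (1R,3S,4R,5S)-3,4,5-trihydroxy-1-[2-(oxazol-5-ylmethyl)oxazol-4-yl]hexyl hexadecanoate | CCCCCCCCCCCCCCCC(=O)O[C@H](C[C@H](O)[C@H](O)[C@H](C)O)c1coc(Cc2cnco2)n1 | target

**Step count**

Total: 16 steps. Longest linear sequence: 15 steps (steps 1–11 and 13–16, from L-fucose); the amide branch is one step (step 12).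

**Steps most likely to fail**

Step 13 (ring A closure). Alkylation may occur at the amide nitrogen or at the nitrogen of ring B instead of the amide oxygen. The sequence may stall at the hydroxyoxazoline stage. The α-silyloxy ketone may enolise and lose its configuration, or the liberated acid may strip the silyl ether. The fallback is a Davidson oxazole synthesis, which makes the O1–C5 bond first and brings nitrogen in as ammonia. It sets out from bromoketone 16 and acid 17 and returns at 22. The caesium salt of 17 (Cs2CO3, DMF, rt) should displace bromide from 16 to give (3R,5S,6R,7S)-5,6,7-tris(benzyloxy)-3-(tert-butyldimethylsilyloxy)-2-oxooctyl 2-(oxazol-5-yl)acetate F1. Heating F1 with NH4OAc and AcOH in toluene at 100 °C should condense ammonia with the ketone and close the ring onto the ester carbonyl to give 22.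

Step 11 (bromoalkyne hydration). Water addition may be slow because the propargylic silyloxy group deactivates the adjacent alkyne carbon inductively. The catalyst may be diverted into C–Br activation or ionisation at the propargylic position. The C5 benzyloxy oxygen may add to the activated alkyne in place of water. The fallback separates hydration from bromination; it sets out from 14 and returns at 16. K2CO3 in MeOH should remove the C-silyl group to give (3R,5S,6R,7S)-5,6,7-tris(benzyloxy)-3-(tert-butyldimethylsilyloxy)oct-1-yne F2. Markovnikov hydration of this terminal alkyne ((IPr)AuCl/AgSbF6 cat., 1,4-dioxane/H2O, 60 °C) should give (3R,5S,6R,7S)-5,6,7-tris(benzyloxy)-3-(tert-butyldimethylsilyloxy)octan-2-one F3. Kinetic enolisation on the methyl side (LiHMDS, TMSCl, THF, −78 °C) should give (3R,5S,6R,7S)-5,6,7-tris(benzyloxy)-3-(tert-butyldimethylsilyloxy)-2-(trimethylsilyloxy)oct-1-ene F4. NBS in THF at 0 °C should then brominate the enol silane to give 16.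

Step 16 (global debenzylation). The C1–O ester bond next to ring A is activated like a benzylic one and may undergo hydrogenolysis. The two oxazole nitrogens may bind the catalyst and slow debenzylation. Once the C3 hydroxyl is free, the acyl group may migrate from O1 to O3 on prolonged reaction. The fallback is a non-reductive Lewis-acid debenzylation; it sets out from 25 and arrives directly at 26. BCl3 in excess with pentamethylbenzene as cation scavenger in CH2Cl2 at −78 °C, quenched with MeOH at low temperature, should cleave the three benzyl ethers without hydrogen or metal. This fallback makes no new compound (entry F0).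

**Further compounds**

F1 | step 13 | (3R,5S,6R,7S)-5,6,7-tris(benzyloxy)-3-(tert-butyldimethylsilyloxy)-2-oxooctyl 2-(oxazol-5-yl)acetate | O=C(Cc1cnco1)OCC(=O)[C@H](O[Si](C)(C)C(C)(C)C)C[C@H](OCc1ccccc1)[C@H](OCc1ccccc1)[C@H](C)OCc1ccccc1
F2 | step 11 | (3R,5S,6R,7S)-5,6,7-tris(benzyloxy)-3-(tert-butyldimethylsilyloxy)oct-1-yne | C#C[C@H](O[Si](C)(C)C(C)(C)C)C[C@H](OCc1ccccc1)[C@H](OCc1ccccc1)[C@H](C)OCc1ccccc1
F3 | step 11 | (3R,5S,6R,7S)-5,6,7-tris(benzyloxy)-3-(tert-butyldimethylsilyloxy)octan-2-one | CC(=O)[C@H](O[Si](C)(C)C(C)(C)C)C[C@H](OCc1ccccc1)[C@H](OCc1ccccc1)[C@H](C)OCc1ccccc1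
F4 | step 11 | (3R,5S,6R,7S)-5,6,7-tris(benzyloxy)-3-(tert-butyldimethylsilyloxy)-2-(trimethylsilyloxy)oct-1-ene | C=C(O[Si](C)(C)C)[C@H](O[Si](C)(C)C(C)(C)C)C[C@H](OCc1ccccc1)[C@H](OCc1ccccc1)[C@H](C)OCc1ccccc1
F0 | step 16 | none | none
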